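A direct plan would add the C13 lithium acetylide A1 to the bis(triisopropylsilyl)-protected aryl aldehyde A2 and carbonylate the resulting propargylic alcohol A3 with CO under Pd2(dba)3–dppb catalysis to the racemic γ-aryl butenolide A4.
It would then set C2 by an isomerising dynamic kinetic alcoholysis of A4 to the (S)-keto ester A5 and finish with fluoride.
The enantioselective alcoholysis would be its weakest step: it would be a reaction without precedent, the sense and level of induction could not be predicted, and C2 would rest on a proton transfer to an intermediate that racemises by design.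
The cyclocarbonylation would be the second: it would need CO at 40 atm with H2 at 95 °C beside two trisubstituted alkenes, and the stereocentre it makes would have to be erased again.

The target is a 1,4-dicarbonyl compound whose only stereocentre, C2, sits between the C1 carboxyl group and the CH2 of the aryl ketone; the route cuts exactly this C2–CH2 bond. An ynamide carrying C1, C2 and the homogeranyl chain and an enantiopure 1-arylvinyl p-tolyl sulfoxide are joined by acid catalysis. One charge-accelerated [3,3]-sulfonium rearrangement forms the C2–CH2 bond, delivers both carbonyl groups at their final oxidation level and hands the chirality of sulfur on to C2. No carbon monoxide, no lactone and no stereodefining proton transfer are needed, and the auxiliary and the allyl ethers leave under non-epimerising conditions.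

Key step: step 6

Remark: C1 is the carboxyl carbon, C2 the stereocentre and C3–C11 the chain of the undecadienoic acid; the SMILES centre [C@@H] of the target corresponds to (2S).

Step 1
Reactants: 1 propyne; 2 geranyl bromide [(2E)-1-bromo-3,7-dimethylocta-2,6-diene]; 3 N-bromosuccinimide
Product: 6 (5E)-1-bromo-6,10-dimethylundeca-5,9-dien-1-yne, via 1,3-dilithiopropyne 4 (not isolated), via lithium acetylide 5 (not isolated)
Conditions: propyne (1.1 equiv), n-BuLi (2.2 equiv), TMEDA (1.1 equiv), Et2O–hexane, −78 °C → rt; 2 (1.0 equiv), THF, −78 → 0 °C; NBS (1.15 equiv), THF, −78 °C → rt; H2O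
Reagents that add atoms: N-bromosuccinimide (3), O=C1CCC(=O)N1Br
Why: Double deprotonation of propyne gives the propargyl/acetylide dianion, whose propargylic carbon displaces bromide from C1 of geranyl bromide (SN2, E-alkene untouched), and the remaining lithium acetylide is brominated at carbon by NBS (electrophilic halogenation of an acetylide) much faster than NBS attacks the trisubstituted alkenes at −78 °C; no stereocentre is formed.

Step 2
Reactants: 6 (5E)-1-bromo-6,10-dimethylundeca-5,9-dien-1-yne; 7 1,3-oxazolidin-2-one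
Product: 8 3-[(5E)-6,10-dimethylundeca-5,9-dien-1-yn-1-yl]-1,3-oxazolidin-2-one
Conditions: 7 (1.2 equiv), CuSO4·5H2O (10 mol%), 1,10-phenanthroline (20 mol%), K3PO4 (2 equiv), toluene, 70 °C, Ar
Reagents that add atoms: 1,3-oxazolidin-2-one (7), O=C1NCCO1
Why: Copper-catalysed amidation of a 1-bromoalkyne (Ullmann-type C(sp)–N coupling through a copper amidate) is the standard entry to N-alkynyl oxazolidinones; it is not oxidative, so the two trisubstituted alkenes are left alone, and no stereocentre is formed.

Step 3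
Reactants: 9 1-(2,5-dihydroxyphenyl)ethan-1-one; 10 allyl bromide (3-bromoprop-1-ene)
Product: 11 1-[2,5-bis(prop-2-en-1-yloxy)phenyl]ethan-1-one
Conditions: 10 (2.5 equiv), K2CO3 (3 equiv), DMF, 60 °C
Reagents that add atoms: allyl bromide (10), C=CCBr
Why: Williamson ether synthesis in which carbonate alkylates both phenols (warm DMF for the hydrogen-bonded 2-OH); allyl ethers should withstand the organometallic, acid-catalysed and LiOOH steps and leave at the end under neutral conditions, and no stereocentre is involved.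

Step 4
Reactants: 11 1-[2,5-bis(prop-2-en-1-yloxy)phenyl]ethan-1-one; 12 2,4,6-tri(propan-2-yl)benzenesulfonohydrazide
Product: 13 N′-{1-[2,5-bis(prop-2-en-1-yloxy)phenyl]ethylidene}-2,4,6-tri(propan-2-yl)benzenesulfonohydrazide
Conditions: 12 (1.05 equiv), HCl (2 mol%), MeCN, rt
Reagents that add atoms: 2,4,6-tri(propan-2-yl)benzenesulfonohydrazide (12), CC(C)c1cc(C(C)C)c(S(=O)(=O)NN)c(C(C)C)c1
Why: Acid-catalysed condensation to the sulfonyl hydrazone, whose 2,4,6-triisopropylphenyl group blocks ortho-metalation of the sulfonyl ring in the Shapiro reaction that follows; no stereocentre is formed.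

Step 5
Reactants: 13 the sulfonyl hydrazone; 14 menthyl 4-methylbenzenesulfinate
Product: 17 2-[1-(4-methylbenzenesulfinyl)ethenyl]-1,4-bis(prop-2-en-1-yloxy)benzene, via 1-arylvinyllithium 15 (not isolated), via 1-arylvinylmagnesium bromide 16 (not isolated)
Conditions: n-BuLi (2.05 equiv), THF, −78 → 0 °C; MgBr2·OEt2 (1.2 equiv), −78 °C; then added to 14 (1.3 equiv), THF, −78 → −40 °C; H2O
Reagents that add atoms: menthyl 4-methylbenzenesulfinate (14), CC1CCC(C(C1)OS(=O)c1ccc(C)cc1)C(C)C
Why: The Shapiro reaction (double deprotonation, loss of sulfinate and N2) gives the 1-arylvinyllithium, transmetalation to magnesium tempers it, and Andersen substitution at sulfur of the diastereomerically pure menthyl sulfinate proceeds with inversion to the sulfoxide.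

Step 6
Reactants: 8 the ynamide; 17 the vinyl sulfoxide (enantiomer giving 2S); 18 water
Product: 22 3-[(2S,5E)-2-{2-[2,5-bis(prop-2-en-1-yloxy)phenyl]-2-oxoethyl}-6,10-dimethylundeca-5,9-dienoyl]-1,3-oxazolidin-2-one, via keteniminium ion 19 (not isolated), via O-sulfonium ketene aminal 20 (not isolated), via thionium ion 21 (not isolated)
Conditions: 8 (1.2 equiv), 17 (1.0 equiv), HN(SO2CF3)2 (10 mol%), CH2Cl2 (0.1 M), −40 → 0 °C; then H2O (10 equiv), THF, 0 °C → rt; NaHCO3
Reagents that add atoms: water (18), O
Why: HN(SO2CF3)2 protonates the ynamide at C2 to keteniminium ion 19, the sulfoxide oxygen adds to C1 on the side away from the chain to give the (E)-O-sulfonium ketene N,O-acetal 20, and a charge-accelerated [3,3]-sigmatropic rearrangement forms the C2–CH2 bond as the S–O bond breaks, leaving the imide carbonyl and thionium ion 21, which water hydrolyses to the aryl ketone with loss of 4-methylbenzenethiol and return of the acid. The closest known reaction type is the acid-catalysed sulfonium [3,3] rearrangement of ynamides with enantioenriched vinyl sulfoxides to 1,4-dicarbonyl compounds, a relative of the redox α-arylation of ynamides with aryl sulfoxides. No ring is closed, the six-membered chair being only the transition state. The new stereocentre C2 is controlled by the sulfur stereocentre through the chair that keeps the chain pseudo-equatorial (fixed by the E geometry of 20) and the p-tolyl group pseudo-equatorial on sulfur, and because the aryl group on the neighbouring vinyl carbon could alter this preference the sense would be assigned on the first run. The step needs the vinyl and not the p-tolyl terminus to rearrange, which the vinyl path secures by avoiding dearomatisation, and it needs the sulfoxide and not the C5=C6 alkene to capture 19, which the basic sulfoxide present in excess over the catalytic acid and the low temperature should secure.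

Step 7
Reactants: 22 the keto imide; 23 hydrogen peroxide
Product: 25 (2S,5E)-2-{2-[2,5-bis(prop-2-en-1-yloxy)phenyl]-2-oxoethyl}-6,10-dimethylundeca-5,9-dienoic acid, via lithium peroxycarboxylate 24 (not isolated)
Conditions: LiOH·H2O (2 equiv), 30% H2O2 (4 equiv), THF–H2O (3:1), 0 °C; Na2SO3; 1 M HCl to pH 3
Reagents that add atoms: hydrogen peroxide (23), OO
Why: Hydroperoxide attacks the exocyclic imide carbonyl selectively (standard LiOOH cleavage of an N-acyl oxazolidinone), sulfite reduces the peroxy acid salt, and the mild base at 0 °C should not epimerise C2 or touch the allyl ethers, the aryl ketone or the alkenes.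

Step 8
Reactants: 25 the bis(allyl ether) keto acid
Product: 26 (2S,5E)-2-[2-(2,5-dihydroxyphenyl)-2-oxoethyl]-6,10-dimethylundeca-5,9-dienoic acid (target)
Conditions: Pd(PPh3)4 (5 mol%), morpholine (6 equiv), degassed THF, rt, Ar; degassed 1 M HCl work-up
Reagents that add atoms: none
Why: Zerovalent palladium ionises both aryl allyl ethers to π-allyl complexes that morpholine captures (Tsuji–Trost deallylation), a neutral deprotection without oxidant, reductant or strong acid that should leave the trisubstituted alkenes, the keto acid and the (2S) centre untouched, while degassed solvents keep the hydroquinone from oxidising.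

## Compound list

1 | propyne | CC#C | starting material
2 | geranyl bromide, (2E)-1-bromo-3,7-dimethylocta-2,6-diene | CC(C)=CCC/C(C)=C/CBr | starting material
3 | N-bromosuccinimide | O=C1CCC(=O)N1Br | starting material
4 | 1,3-dilithiopropyne | [Li]CC#C[Li] | intermediate
5 | lithium (5E)-6,10-dimethylundeca-5,9-dien-1-yn-1-ide | CC(C)=CCC/C(C)=C/CCC#C[Li] | intermediate
6 | (5E)-1-bromo-6,10-dimethylundeca-5,9-dien-1-yne | CC(C)=CCC/C(C)=C/CCC#CBr | intermediate
7 | 1,3-oxazolidin-2-one | O=C1NCCO1 | starting material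
8 | 3-[(5E)-6,10-dimethylundeca-5,9-dien-1-yn-1-yl]-1,3-oxazolidin-2-one | CC(C)=CCC/C(C)=C/CCC#CN1CCOC1=O | intermediate
9 | 1-(2,5-dihydroxyphenyl)ethan-1-one | CC(=O)c1cc(O)ccc1O | starting material
10 | allyl bromide, 3-bromoprop-1-ene | C=CCBr | starting material
11 | 1-[2,5-bis(prop-2-en-1-yloxy)phenyl]ethan-1-one | CC(=O)c1cc(OCC=C)ccc1OCC=C | intermediate
12 | 2,4,6-tri(propan-2-yl)benzenesulfonohydrazide | CC(C)c1cc(C(C)C)c(S(=O)(=O)NN)c(C(C)C)c1 | starting material
13 | N′-{1-[2,5-bis(prop-2-en-1-yloxy)phenyl]ethylidene}-2,4,6-tri(propan-2-yl)benzenesulfonohydrazide | CC(=NNS(=O)(=O)c1c(C(C)C)cc(C(C)C)cc1C(C)C)c1cc(OCC=C)ccc1OCC=C | intermediate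
14 | menthyl 4-methylbenzenesulfinate (crystalline diastereomer, one enantiomer; stereocentres of 14, 17, 20 and F6 left unspecified in the SMILES) | CC1CCC(C(C1)OS(=O)c1ccc(C)cc1)C(C)C | starting material
15 | {1-[2,5-bis(prop-2-en-1-yloxy)phenyl]ethenyl}lithium | [Li]C(=C)c1cc(OCC=C)ccc1OCC=C | intermediate
16 | {1-[2,5-bis(prop-2-en-1-yloxy)phenyl]ethenyl}magnesium bromide | Br[Mg]C(=C)c1cc(OCC=C)ccc1OCC=C | intermediate
17 | 2-[1-(4-methylbenzenesulfinyl)ethenyl]-1,4-bis(prop-2-en-1-yloxy)benzene | C=C(c1cc(OCC=C)ccc1OCC=C)S(=O)c1ccc(C)cc1 | intermediate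
18 | water | O | starting material
19 | 3-[(5E)-6,10-dimethylundeca-1,5,9-trien-1-ylidene]-2-oxo-1,3-oxazolidin-3-ium bis(trifluoromethanesulfonyl)azanide (keteniminium ion) | CC(C)=CCC/C(C)=C/CCC=C=[N+]1CCOC1=O.O=S(=O)([N-]S(=O)(=O)C(F)(F)F)C(F)(F)F | intermediate
20 | {1-[2,5-bis(prop-2-en-1-yloxy)phenyl]ethenyl}{[(1E,5E)-6,10-dimethyl-1-(2-oxo-1,3-oxazolidin-3-yl)undeca-1,5,9-trien-1-yl]oxy}(4-methylphenyl)sulfonium bis(trifluoromethanesulfonyl)azanide | CC(C)=CCC/C(C)=C/CC/C=C(\N1CCOC1=O)O[S+](C(=C)c1cc(OCC=C)ccc1OCC=C)c1ccc(C)cc1.O=S(=O)([N-]S(=O)(=O)C(F)(F)F)C(F)(F)F | intermediate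
21 | [(3S,6E)-1-[2,5-bis(prop-2-en-1-yloxy)phenyl]-7,11-dimethyl-3-(2-oxo-1,3-oxazolidine-3-carbonyl)dodeca-6,10-dien-1-ylidene](4-methylphenyl)sulfonium bis(trifluoromethanesulfonyl)azanide (thionium ion) | CC(C)=CCC/C(C)=C/CC[C@@H](CC(=[S+]c1ccc(C)cc1)c1cc(OCC=C)ccc1OCC=C)C(=O)N1CCOC1=O.O=S(=O)([N-]S(=O)(=O)C(F)(F)F)C(F)(F)F | intermediate
22 | 3-[(2S,5E)-2-{2-[2,5-bis(prop-2-en-1-yloxy)phenyl]-2-oxoethyl}-6,10-dimethylundeca-5,9-dienoyl]-1,3-oxazolidin-2-one | CC(C)=CCC/C(C)=C/CC[C@@H](CC(=O)c1cc(OCC=C)ccc1OCC=C)C(=O)N1CCOC1=O | intermediate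
23 | hydrogen peroxide | OO | starting material
24 | lithium (2S,5E)-2-{2-[2,5-bis(prop-2-en-1-yloxy)phenyl]-2-oxoethyl}-6,10-dimethylundeca-5,9-dieneperoxoate | CC(C)=CCC/C(C)=C/CC[C@@H](CC(=O)c1cc(OCC=C)ccc1OCC=C)C(=O)O[O-].[Li+] | intermediate
25 | (2S,5E)-2-{2-[2,5-bis(prop-2-en-1-yloxy)phenyl]-2-oxoethyl}-6,10-dimethylundeca-5,9-dienoic acid | CC(C)=CCC/C(C)=C/CC[C@@H](CC(=O)c1cc(OCC=C)ccc1OCC=C)C(=O)O | intermediate
26 | (2S,5E)-2-[2-(2,5-dihydroxyphenyl)-2-oxoethyl]-6,10-dimethylundeca-5,9-dienoic acid | CC(C)=CCC/C(C)=C/CC[C@@H](CC(=O)c1cc(O)ccc1O)C(=O)O | target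

Total step count: 8 (steps 1–2 make the ynamide, steps 3–5 the sulfoxide, steps 6–8 join and finish).
Longest linear sequence: 6 steps (steps 3, 4, 5, 6, 7 and 8, from 9).

Steps most likely to fail

Step 6 (key step). What may go wrong: capture of keteniminium ion 19 by the C5=C6 alkene or acid-induced cyclisation of the 1,5-diene; incomplete chirality transfer from sulfur; slow turnover of the acid while the proton is held in thionium ion 21, or loss of that proton to a vinyl sulfide that hydrolyses slowly. The fallback is an auxiliary-controlled enolate alkylation that avoids both the keteniminium ion and the sulfoxide; it would set out from 6 and 11 and come back at 25. Hydroboration of bromoalkyne 6 with dicyclohexylborane followed by NaOH/H2O2, which converts a 1-bromoalkyne into the carboxylic acid, would give (5E)-6,10-dimethylundeca-5,9-dienoic acid F1. Pivaloyl chloride and Et3N would turn acid F1 into (5E)-6,10-dimethylundeca-5,9-dienoic 2,2-dimethylpropanoic anhydride F2, and the lithium salt of (4R)-4-benzyl-1,3-oxazolidin-2-one would open anhydride F2 at the less hindered carbonyl to give (4R)-4-benzyl-3-[(5E)-6,10-dimethylundeca-5,9-dienoyl]-1,3-oxazolidin-2-one F3. Ketone 11 and CuBr2 in ethyl acetate would give 2-bromo-1-[2,5-bis(prop-2-en-1-yloxy)phenyl]ethan-1-one F4. The sodium enolate of imide F3 (NaHMDS, THF, −78 °C) would be alkylated by bromo ketone F4 on the face away from the benzyl group (Evans alkylation) to (4R)-4-benzyl-3-[(2S,5E)-2-{2-[2,5-bis(prop-2-en-1-yloxy)phenyl]-2-oxoethyl}-6,10-dimethylundeca-5,9-dienoyl]-1,3-oxazolidin-2-one F5, and the LiOOH conditions of step 7 would turn imide F5 into 25. Step 5 can give either sulfoxide enantiomer (17 or F6) from the corresponding menthyl sulfinate, 17 being the one chosen by trial in step 6.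

Step 5. What may go wrong: metalation of the allyl ethers or of the arene in competition with the Shapiro fragmentation; ligand exchange at sulfur by the vinyl organometallic, which would erode the enantiopurity. The fallback uses no vinyl organometallic and no zerovalent palladium (which, with a thiol present, would strip the allyl ethers); it would run from 11 back to 17. Condensation of ketone 11 with 4-methylbenzenethiol under TiCl4 and Et3N in THF (0 °C → rt) would give 2-{1-[(4-methylphenyl)sulfanyl]ethenyl}-1,4-bis(prop-2-en-1-yloxy)benzene F7. Enantioselective sulfoxidation of vinyl sulfide F7 with Ti(OiPr)4, cumene hydroperoxide and the enantiomer of diethyl tartrate that favours the required sulfoxide (Kagan oxidation) would then give 17, whose enantiomeric purity would be raised by crystallisation if needed.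

Step 2. What may go wrong: reductive homocoupling of the bromoalkyne, or its decomposition under base before the C–N bond forms. The fallback is an oxidative C–H/N–H coupling and would run from 5 back to 8. Quenching acetylide 5 with water instead of NBS would give (5E)-6,10-dimethylundeca-5,9-dien-1-yne F8, and terminal alkyne F8 would be coupled with 7 under CuCl2, pyridine, Na2CO3 and O2 (1 atm) in toluene at 70 °C with slow addition of the alkyne to give 8.

Further compounds
F1 | step 6 | (5E)-6,10-dimethylundeca-5,9-dienoic acid | CC(C)=CCC/C(C)=C/CCCC(=O)O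
F2 | step 6 | (5E)-6,10-dimethylundeca-5,9-dienoic 2,2-dimethylpropanoic anhydride | CC(C)=CCC/C(C)=C/CCCC(=O)OC(=O)C(C)(C)C
F3 | step 6 | (4R)-4-benzyl-3-[(5E)-6,10-dimethylundeca-5,9-dienoyl]-1,3-oxazolidin-2-one | CC(C)=CCC/C(C)=C/CCCC(=O)N1C(=O)OC[C@H]1Cc1ccccc1
F4 | step 6 | 2-bromo-1-[2,5-bis(prop-2-en-1-yloxy)phenyl]ethan-1-one | BrCC(=O)c1cc(OCC=C)ccc1OCC=C
F5 | step 6 | (4R)-4-benzyl-3-[(2S,5E)-2-{2-[2,5-bis(prop-2-en-1-yloxy)phenyl]-2-oxoethyl}-6,10-dimethylundeca-5,9-dienoyl]-1,3-oxazolidin-2-one | CC(C)=CCC/C(C)=C/CC[C@@H](CC(=O)c1cc(OCC=C)ccc1OCC=C)C(=O)N1C(=O)OC[C@H]1Cc1ccccc1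
F6 | step 6 | 2-[1-(4-methylbenzenesulfinyl)ethenyl]-1,4-bis(prop-2-en-1-yloxy)benzene (enantiomer of 17) | C=C(c1cc(OCC=C)ccc1OCC=C)S(=O)c1ccc(C)cc1
F7 | step 5 | 2-{1-[(4-methylphenyl)sulfanyl]ethenyl}-1,4-bis(prop-2-en-1-yloxy)benzene | C=C(Sc1ccc(C)cc1)c1cc(OCC=C)ccc1OCC=C
F8 | step 2 | (5E)-6,10-dimethylundeca-5,9-dien-1-yne | CC(C)=CCC/C(C)=C/CCC#C
A1 | direct plan | lithium (5E)-6,10-dimethylundeca-5,9-dien-1-yn-1-ide | CC(C)=CCC/C(C)=C/CCC#C[Li]
A2 | direct plan | 2,5-bis(triisopropylsilyloxy)benzaldehyde | O=Cc1cc(O[Si](C(C)C)(C(C)C)C(C)C)ccc1O[Si](C(C)C)(C(C)C)C(C)C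
A3 | direct plan | racemic (6E)-1-[2,5-bis(triisopropylsilyloxy)phenyl]-7,11-dimethyldodeca-6,10-dien-2-yn-1-ol | CC(C)=CCC/C(C)=C/CCC#CC(O)c1cc(O[Si](C(C)C)(C(C)C)C(C)C)ccc1O[Si](C(C)C)(C(C)C)C(C)C
A4 | direct plan | racemic 5-[2,5-bis(triisopropylsilyloxy)phenyl]-3-[(3E)-4,8-dimethylnona-3,7-dien-1-yl]furan-2(5H)-one | CC(C)=CCC/C(C)=C/CCC1=CC(c2cc(O[Si](C(C)C)(C(C)C)C(C)C)ccc2O[Si](C(C)C)(C(C)C)C(C)C)OC1=O
A5 | direct plan | 2-(trimethylsilyl)ethyl (2S,5E)-2-{2-[2,5-bis(triisopropylsilyloxy)phenyl]-2-oxoethyl}-6,10-dimethylundeca-5,9-dienoate | CC(C)=CCC/C(C)=C/CC[C@@H](CC(=O)c1cc(O[Si](C(C)C)(C(C)C)C(C)C)ccc1O[Si](C(C)C)(C(C)C)C(C)C)C(=O)OCC[Si](C)(C)C
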